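**Plan**

1. Retrosynthetic cuts: first the C(sp)–C(sp3) bond between the alkyne terminus and the OCH2CH2 chain, giving terminal alkyne 7 and 2-iodoethyl 3-methylbutanoate 10; then the two ester C(=O)–O bonds; last the thiophene C5'–C(sp) bond.
2. Forward: the 2,2'-bithiophene is bought intact as bromo aldehyde 1, so no ring is made. The alkyne is installed by Sonogashira coupling, the aldehyde is reduced and the silyl group removed in one pot, and the senecioate is made by Steglich esterification. The side chain is joined last by a photoinduced copper-catalysed radical alkynylation.
3. Enabling feature: the terminal sp C–H is conjugated through the C≡C bond with the two thiophene rings. It is acidic and gives a copper(I) acetylide that absorbs visible light and is strongly reducing when excited. The O–CH2–CH2 unit gives a 2-(acyloxy)ethyl radical whose 1,2-acyloxy shift is degenerate. Both esters are spared because no strong base or carbon nucleophile is used.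
4. Stereochemistry: there is none to set. The target has no stereocentre, and its one alkene carries two identical methyl groups.

Key step: step 5

Assumption: the target SMILES has no stereogenic element, so the compound is achiral and the requirement of a single enantiomer is met as drawn.

**Route**

Step 1
Reactants: 1 5'-bromo-[2,2'-bithiophene]-5-carbaldehyde; 2 ethynyltrimethylsilane
Product: 3 5'-[(trimethylsilyl)ethynyl]-[2,2'-bithiophene]-5-carbaldehyde
Conditions: PdCl2(PPh3)2 (2 mol%), CuI (4 mol%), Et3N (3 equiv), THF, 40 °C, Ar
Reagents that add atoms: none
Why: Sonogashira coupling; the 2-bromothiophene carbon of the electron-poor formyl-bithiophene should undergo oxidative addition readily, and the aldehyde is inert under these conditions.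

Step 2
Reactants: 3 5'-[(trimethylsilyl)ethynyl]-[2,2'-bithiophene]-5-carbaldehyde
Product: 5 (5'-ethynyl-[2,2'-bithiophen]-5-yl)methanol, via silylalkynyl alcohol 4 (not isolated)
Conditions: NaBH4, MeOH/THF, 0 °C; then K2CO3, rt; aq NH4Cl work-up
Reagents that add atoms: none
Why: Borohydride reduction of the aryl aldehyde followed by base-mediated methanolysis of the C(sp)–Si bond in the same pot; no ester is present yet, so the basic methanol does no harm.

Step 3
Reactants: 5 (5'-ethynyl-[2,2'-bithiophen]-5-yl)methanol; 6 3-methylbut-2-enoic acid
Product: 7 (5'-ethynyl-[2,2'-bithiophen]-5-yl)methyl 3-methylbut-2-enoate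
Conditions: DCC (1.2 equiv), DMAP (10 mol%), CH2Cl2, 0 °C to rt, dark
Reagents that add atoms: none
Why: Steglich esterification; the near-neutral carbodiimide conditions avoid the acid that would ionise the electron-rich thienylmethyl alcohol, and they avoid the acid chloride/amine combination that tends to move the double bond out of conjugation through a vinylketene.

Step 4
Reactants: 8 2-iodoethanol; 9 3-methylbutanoyl chloride
Product: 10 2-iodoethyl 3-methylbutanoate
Conditions: pyridine (1.5 equiv), CH2Cl2, 0 °C to rt, dark
Reagents that add atoms: none
Why: Acylation of a primary alcohol with an acid chloride; the primary iodide is not displaced by pyridine at this temperature on the time scale of the acylation.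

Step 5
Reactants: 7 (5'-ethynyl-[2,2'-bithiophen]-5-yl)methyl 3-methylbut-2-enoate; 10 2-iodoethyl 3-methylbutanoate
Product: 11 {5'-[4-(3-methylbutanoyloxy)but-1-yn-1-yl]-[2,2'-bithiophen]-5-yl}methyl 3-methylbut-2-enoate
Conditions: CuCl (10 mol%), 2,2':6',2''-terpyridine (10 mol%), K2CO3 (2 equiv), 10 (1.5 equiv), degassed MeCN, blue LEDs (450 nm), rt, Ar
Reagents that add atoms: none
Why: K2CO3 and Cu(I)/terpyridine convert the acidic, bithienyl-conjugated C(sp)–H of 7 into a copper(I) acetylide whose extended bithienylethynyl chromophore absorbs blue light; the excited acetylide transfers one electron to the C–I bond of 10, which fragments to iodide and the primary 2-(3-methylbutanoyloxy)ethyl radical, and this radical is captured by the copper(II) acetylide to give a Cu(III) alkyl alkynyl species that reductively eliminates the C(sp)–C(sp3) bond. The closest known reaction type is the photoinduced copper-catalysed coupling of terminal aryl alkynes with unactivated alkyl iodides, a radical Sonogashira-type alkylation. No ring is closed and no stereocentre is formed. The step needs cross-coupling to win over oxidative homodimerisation of the alkyne, which exclusion of oxygen and the tridentate terpyridine ligand should secure, and it needs both esters to survive, which the carbonate base and the absence of any organometallic nucleophile should secure. The radical itself should be well behaved: its 1,2-acyloxy shift is degenerate, and addition to the β,β-disubstituted enoate or to the thiophene rings should be slower than capture at copper.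

**Compound list**

1 | 5'-bromo-[2,2'-bithiophene]-5-carbaldehyde | O=Cc1ccc(-c2ccc(Br)s2)s1 | starting material
2 | ethynyltrimethylsilane | C#C[Si](C)(C)C | starting material
3 | 5'-[(trimethylsilyl)ethynyl]-[2,2'-bithiophene]-5-carbaldehyde | O=Cc1ccc(-c2ccc(C#C[Si](C)(C)C)s2)s1 | intermediate
4 | {5'-[(trimethylsilyl)ethynyl]-[2,2'-bithiophen]-5-yl}methanol | OCc1ccc(-c2ccc(C#C[Si](C)(C)C)s2)s1 | intermediate (not isolated)
5 | (5'-ethynyl-[2,2'-bithiophen]-5-yl)methanol | OCc1ccc(-c2ccc(C#C)s2)s1 | intermediate
6 | 3-methylbut-2-enoic acid (senecioic acid) | CC(C)=CC(=O)O | starting material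
7 | (5'-ethynyl-[2,2'-bithiophen]-5-yl)methyl 3-methylbut-2-enoate | CC(C)=CC(=O)OCc1ccc(-c2ccc(C#C)s2)s1 | intermediate
8 | 2-iodoethanol | OCCI | starting material
9 | 3-methylbutanoyl chloride (isovaleryl chloride) | CC(C)CC(=O)Cl | starting material
10 | 2-iodoethyl 3-methylbutanoate | CC(C)CC(=O)OCCI | intermediate
11 | {5'-[4-(3-methylbutanoyloxy)but-1-yn-1-yl]-[2,2'-bithiophen]-5-yl}methyl 3-methylbut-2-enoate | CC(C)=CC(=O)OCc1ccc(-c2ccc(C#CCCOC(=O)CC(C)C)s2)s1 | target

Total step count: 5. Longest linear sequence: 4 (steps 1, 2, 3, 5).

**Steps most likely to fail**

Step 5. The alkyne may dimerise oxidatively, the light-sensitive bithienylacetylene may degrade under irradiation, or the alkyl partner may be lost by over-reduction and β-elimination of isovalerate before the C–C bond forms. The fallback moves the union to the thiophene–alkyne bond and sets out from 1. Reduction of 1 with NaBH4 in MeOH should give (5'-bromo-[2,2'-bithiophen]-5-yl)methanol F1. Esterification of this with 6 (DCC, DMAP, CH2Cl2) should give (5'-bromo-[2,2'-bithiophen]-5-yl)methyl 3-methylbut-2-enoate F2. Separately, but-3-yn-1-ol (C#CCCO) is acylated with 9 and pyridine to but-3-yn-1-yl 3-methylbutanoate F3. Sonogashira coupling of the last two (PdCl2(PPh3)2, CuI, Et3N, THF, 40 °C) comes back to the route at 11.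

Step 3. The double bond may migrate out of conjugation through the DMAP-activated acyl species, the activated acid may rearrange to the N-acylurea, or the electron-rich thienylmethyl alcohol may ionise and self-condense. The fallback activates the alcohol in place of the acid and sets out from 5. Mitsunobu esterification of 5 with 6 (PPh3, DIAD, THF, 0 °C) should give 7 directly by carboxylate displacement, so it comes back to the route at 7 and no new compound arises.

Step 2. The free ethynyl carbinol may oligomerise or decompose in air and light while it carries both the free alkyne and the free hydroxyl group, or the desilylation may stay incomplete in the borate-containing medium. The fallback carries the silyl group through the esterification and sets out from 3. Reduction with NaBH4 alone (MeOH/THF, 0 °C) and isolation gives 4. Esterification with 6 (DCC, DMAP, CH2Cl2) should give {5'-[(trimethylsilyl)ethynyl]-[2,2'-bithiophen]-5-yl}methyl 3-methylbut-2-enoate F4. Desilylation with acetic-acid-buffered TBAF (THF, 0 °C) comes back to the route at 7.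

**Further compounds**

F1 | step 5 | (5'-bromo-[2,2'-bithiophen]-5-yl)methanol | OCc1ccc(-c2ccc(Br)s2)s1
F2 | step 5 | (5'-bromo-[2,2'-bithiophen]-5-yl)methyl 3-methylbut-2-enoate | CC(C)=CC(=O)OCc1ccc(-c2ccc(Br)s2)s1
F3 | step 5 | but-3-yn-1-yl 3-methylbutanoate | C#CCCOC(=O)CC(C)C
F0 | step 3 | none | none
F4 | step 2 | {5'-[(trimethylsilyl)ethynyl]-[2,2'-bithiophen]-5-yl}methyl 3-methylbut-2-enoate | CC(C)=CC(=O)OCc1ccc(-c2ccc(C#C[Si](C)(C)C)s2)s1
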